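A direct plan would build ring C first: kojic acid A1 would be brominated, O-methylated and joined to ring B by a Suzuki coupling to give pyranone A2, and the CH2OH group of A2 would be oxidized, activated and homologated with a diazoalkane to the diazo ketone A3.
Ring A would come last: photochemical Wolff rearrangement of A3, [2+2] addition of the ketene to the silyloxyacetylene A4 and a 4π opening/6π closure onto pyranone C3 would give the 7-silyloxyflavone A5, to be unmasked with fluoride.
Its weakest steps would be:
(a) the late benzannulation, which would leave the closure of ring A to a ketene cascade without precedent on the C2=C3 bond of a 4-pyranone, under irradiation, on the most precious material;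
(b) the making of A4, two steps for a volatile, moisture-sensitive ynol ether whose protodesilylation in an alcohol would have to spare the ynol ether itself;
(c) the path from A2 to A3, three steps and a hazardous reagent spent on one added carbon atom.

Hardest here are the four differently treated oxygens (3-OMe, 4'-O-prenyl, free 5- and 7-OH) on a skeleton whose prenyl ether bears neither strong acid, oxidant nor heat; in the new route each oxygen arrives in its own bond-forming event without strong acid, oxidant or light.
Retrosynthesis: the C5–O and C7–O bonds are cut back to C–F bonds, then ring C at O1–C8a and C3–C4 (the key step), then the C1'–C2 ketone bond and the prenyl ether bond.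
Rings A and B are bought as benzene rings; ring C is the only ring formed, from two simple partners, in one operation.
The feature used: on ring A, O1 (at C8a) and the oxygens at C5 and C7 all sit ortho or para to the C4 carbonyl carbon, so ring A can enter as 2,4,6-trifluorobenzoyl chloride. One of its two equivalent ortho fluorides is displaced by the enolate oxygen to close ring C, and the other two C–F bonds become the 5- and 7-hydroxyls.
No ring closure is left to a photochemical ketene cascade, no ynol ether or diazo compound is made, and the 3-methoxy carbon comes in with a bought two-carbon amide.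

Key step: step 3

Remark: in the twofold fluoride displacement the fluoride para to the C4 carbonyl (at C7) is assumed to leave first; the order has no bearing on the product.

Step 1
Reactants: 1 4-bromophenol; 2 1-bromo-3-methylbut-2-ene (prenyl bromide)
Product: 3 1-bromo-4-(3-methylbut-2-enyloxy)benzene
Conditions: K2CO3, acetone, 55 °C
Reagents that add atoms: none
Why: Williamson ether synthesis, in which the phenoxide displaces the primary allylic bromide at its CH2 carbon (SN2) while the aryl bromide is inert to carbonate.

Step 2
Reactants: 3 1-bromo-4-(3-methylbut-2-enyloxy)benzene; 4 N-methoxy-N-methyl-2-methoxyacetamide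
Product: 6 2-methoxy-1-[4-(3-methylbut-2-enyloxy)phenyl]ethan-1-one, via aryllithium 5 (not isolated)
Conditions: n-BuLi (1.05 equiv), THF, −78 °C; then 4 (1.2 equiv), −78 to 0 °C; aq. NH4Cl
Reagents that add atoms: n-butyllithium, [Li]CCCC (its lithium stays only in intermediate 5)
Why: Bromine–lithium exchange followed by a Weinreb ketone synthesis, in which the aryllithium adds once to the N-methoxy-N-methyl amide to give a chelated tetrahedral adduct that releases the ketone only on quenching, so that no tertiary alcohol should form and the prenyl ether is not touched at −78 °C.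

Step 3
Reactants: 6 2-methoxy-1-[4-(3-methylbut-2-enyloxy)phenyl]ethan-1-one; 7 2,4,6-trifluorobenzoyl chloride
Product: 9 5,7-difluoro-3-methoxy-2-[4-(3-methylbut-2-enyloxy)phenyl]-4H-chromen-4-one, via 2-methoxy-1,3-diketone 8 (not isolated)
Conditions: MgBr2·OEt2 (2.5 equiv), i-Pr2NEt (3 equiv), CH2Cl2, 0 °C to rt; aq. NH4Cl wash, solvent exchange (crude 8); then K2CO3 (2 equiv), DMF, 60 °C
Reagents that add atoms: none
Why: MgBr2 binds the methoxy and carbonyl oxygens of 6 so that i-Pr2NEt can remove the α-hydrogen (soft enolization), and the chelated magnesium enolate is acylated at carbon by 7 to form the C3–C4 bond of diketone 8; with K2CO3 in DMF the enolate oxygen on the ring B side then adds to an ortho C–F carbon of the trifluorophenyl ring and fluoride leaves from the Meisenheimer complex, forming the O1–C8a bond. The closest known reaction types are the direct C-acylation of ketones by acid chlorides under soft enolization and the closure of 2-fluorobenzoyl and polyfluorobenzoyl 1,3-dicarbonyl compounds to chromones, flavones and 4-quinolones by intramolecular nucleophilic aromatic substitution. Ring C closes as a six-membered ring by addition–elimination of an oxygen nucleophile at an aromatic carbon, that is at O1–C8a, and not by the usual dehydration at C2. No stereocentre remains, since the CH(OMe) carbon of 8 becomes the sp2 carbon C3. The step needs C- over O-acylation, which the chelated magnesium enolate and the trapping of the more acidic 8 as its enolate should secure, and a single site of ring closure, which is given because the two ortho fluorides are equivalent by symmetry, the para fluoride is out of reach and the other enolate oxygen could only form a four-membered ring. Nothing more acidic than an ammonium salt and no oxidant is present, so the prenyl ether should survive.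

Step 4
Reactants: 9 5,7-difluoro-3-methoxy-2-[4-(3-methylbut-2-enyloxy)phenyl]-4H-chromen-4-one; 10 2-(trimethylsilyl)ethanol
Product: 12 3-methoxy-2-[4-(3-methylbut-2-enyloxy)phenyl]-5,7-bis[2-(trimethylsilyl)ethoxy]-4H-chromen-4-one, via 7-monoether 11 (not isolated)
Conditions: 10 (3 equiv), NaH (2.5 equiv), THF, 0 °C; then 9, THF/DMF (3:1), 0 to 60 °C
Reagents that add atoms: none
Why: Twofold nucleophilic aromatic substitution (addition–elimination), in which the sodium alkoxide of 10 displaces the fluorides para and ortho to the C4 carbonyl group, as is known for fluorinated chromones and flavones, while the neutral ether formed first should leave ring A electrophilic enough for the second displacement, which a free phenoxide would not.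

Step 5
Reactants: 12 3-methoxy-2-[4-(3-methylbut-2-enyloxy)phenyl]-5,7-bis[2-(trimethylsilyl)ethoxy]-4H-chromen-4-one
Product: 13 5,7-dihydroxy-3-methoxy-2-[4-(3-methylbut-2-enyloxy)phenyl]-4H-chromen-4-one (5,7-dihydroxy-3-methoxy-4'-prenyloxyflavone)
Conditions: Bu4NF (4 equiv), THF, 50 °C; then AcOH
Reagents that add atoms: none
Why: Fluoride-induced β-elimination of the two aryl 2-(trimethylsilyl)ethyl ethers, in which attack of fluoride on silicon expels ethene and the phenoxides at C5 and C7, while the methyl and prenyl ethers carry no silicon and should be inert to fluoride.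

**Compound list**

1 | 4-bromophenol | Oc1ccc(Br)cc1 | starting material
2 | 1-bromo-3-methylbut-2-ene (prenyl bromide) | CC(C)=CCBr | starting material
3 | 1-bromo-4-(3-methylbut-2-enyloxy)benzene | CC(C)=CCOc1ccc(Br)cc1 | intermediate
4 | N-methoxy-N-methyl-2-methoxyacetamide | COCC(=O)N(C)OC | starting material
5 | [4-(3-methylbut-2-enyloxy)phenyl]lithium | [Li]c1ccc(OCC=C(C)C)cc1 | intermediate
6 | 2-methoxy-1-[4-(3-methylbut-2-enyloxy)phenyl]ethan-1-one | COCC(=O)c1ccc(OCC=C(C)C)cc1 | intermediate
7 | 2,4,6-trifluorobenzoyl chloride | O=C(Cl)c1c(F)cc(F)cc1F | starting material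
8 | 2-methoxy-1-[4-(3-methylbut-2-enyloxy)phenyl]-3-(2,4,6-trifluorophenyl)propane-1,3-dione (racemic, enolizable) | COC(C(=O)c1ccc(OCC=C(C)C)cc1)C(=O)c1c(F)cc(F)cc1F | intermediate
9 | 5,7-difluoro-3-methoxy-2-[4-(3-methylbut-2-enyloxy)phenyl]-4H-chromen-4-one | COc1c(-c2ccc(OCC=C(C)C)cc2)oc2cc(F)cc(F)c2c1=O | intermediate
10 | 2-(trimethylsilyl)ethanol | C[Si](C)(C)CCO | starting material
11 | 5-fluoro-3-methoxy-2-[4-(3-methylbut-2-enyloxy)phenyl]-7-[2-(trimethylsilyl)ethoxy]-4H-chromen-4-one | COc1c(-c2ccc(OCC=C(C)C)cc2)oc2cc(OCC[Si](C)(C)C)cc(F)c2c1=O | intermediate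
12 | 3-methoxy-2-[4-(3-methylbut-2-enyloxy)phenyl]-5,7-bis[2-(trimethylsilyl)ethoxy]-4H-chromen-4-one | COc1c(-c2ccc(OCC=C(C)C)cc2)oc2cc(OCC[Si](C)(C)C)cc(OCC[Si](C)(C)C)c2c1=O | intermediate
13 | 5,7-dihydroxy-3-methoxy-2-[4-(3-methylbut-2-enyloxy)phenyl]-4H-chromen-4-one | COc1c(-c2ccc(OCC=C(C)C)cc2)oc2cc(O)cc(O)c2c1=O | target

Total step count: 5. Longest linear sequence: 5 steps (from 1 to 13).

Steps most likely to fail:

Step 4. The second displacement, at C5, may stall once the first ether has made ring A richer in electrons, or the alkoxide may add at C2 and open the pyranone ring. The fallback sets out from 6, comes back at 13 and brings ring A in with its oxygens already in place. Commercial 2,4,6-trihydroxybenzoic acid would be condensed with acetone, trifluoroacetic anhydride and CF3CO2H to 5,7-dihydroxy-2,2-dimethyl-4H-1,3-benzodioxin-4-one F1. Silylation (t-BuMe2SiCl, imidazole, DMF) would give 5,7-bis(tert-butyldimethylsilyloxy)-2,2-dimethyl-4H-1,3-benzodioxin-4-one F2. The lithium enolate of 6, made with 2.2 equiv of LiN(SiMe3)2 in THF at −78 °C, would open F2 at its lactone carbonyl with loss of acetone to give 1-[2,4-bis(tert-butyldimethylsilyloxy)-6-hydroxyphenyl]-2-methoxy-3-[4-(3-methylbut-2-enyloxy)phenyl]propane-1,3-dione F3. Warm AcOH would cyclodehydrate F3 to 5,7-bis(tert-butyldimethylsilyloxy)-3-methoxy-2-[4-(3-methylbut-2-enyloxy)phenyl]-4H-chromen-4-one F4, and Bu4NF/AcOH in THF at 0 °C would give 13.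

Step 3. The enolate may be acylated at oxygen, or the α-methoxy diketone may suffer retro-Claisen cleavage before the ring closes. The fallback sets out from 6 and comes back at 8. The lithium enolate of 6, made with LiN(SiMe3)2 in THF at −78 °C, would be added to commercial 2,4,6-trifluorobenzaldehyde to give 3-hydroxy-2-methoxy-1-[4-(3-methylbut-2-enyloxy)phenyl]-3-(2,4,6-trifluorophenyl)propan-1-one F5, a mixture of racemic diastereomers whose two stereocentres are of no consequence. An aldol addition cannot give an enol ester. Dess–Martin oxidation (CH2Cl2, NaHCO3, rt) would then give 8, which would be closed as in the route, if need be under strictly anhydrous conditions.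

Step 5. The fragmentation may stay incomplete at the hindered C5 ether next to the carbonyl group, or the electron-rich phenoxides may decompose slowly on prolonged warming with fluoride. The fallback sets out from 9 and comes back at 13. Allyl alcohol and NaH (THF/DMF, 0 to 60 °C) would give 3-methoxy-2-[4-(3-methylbut-2-enyloxy)phenyl]-5,7-bis(prop-2-enyloxy)-4H-chromen-4-one F6. Pd(PPh3)4 (5 mol %) and morpholine in THF at rt would then remove both allyl groups through π-allyl complexes to give 13. The trisubstituted prenyl ether should ionize far more slowly at zerovalent palladium than the unsubstituted allyl ethers.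

Further compounds
F1 | step 4 | 5,7-dihydroxy-2,2-dimethyl-4H-1,3-benzodioxin-4-one | CC1(C)OC(=O)c2c(O)cc(O)cc2O1
F2 | step 4 | 5,7-bis(tert-butyldimethylsilyloxy)-2,2-dimethyl-4H-1,3-benzodioxin-4-one | CC1(C)OC(=O)c2c(O[Si](C)(C)C(C)(C)C)cc(O[Si](C)(C)C(C)(C)C)cc2O1
F3 | step 4 | 1-[2,4-bis(tert-butyldimethylsilyloxy)-6-hydroxyphenyl]-2-methoxy-3-[4-(3-methylbut-2-enyloxy)phenyl]propane-1,3-dione (racemic, enolizable) | COC(C(=O)c1ccc(OCC=C(C)C)cc1)C(=O)c1c(O)cc(O[Si](C)(C)C(C)(C)C)cc1O[Si](C)(C)C(C)(C)C
F4 | step 4 | 5,7-bis(tert-butyldimethylsilyloxy)-3-methoxy-2-[4-(3-methylbut-2-enyloxy)phenyl]-4H-chromen-4-one | COc1c(-c2ccc(OCC=C(C)C)cc2)oc2cc(O[Si](C)(C)C(C)(C)C)cc(O[Si](C)(C)C(C)(C)C)c2c1=O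
F5 | step 3 | 3-hydroxy-2-methoxy-1-[4-(3-methylbut-2-enyloxy)phenyl]-3-(2,4,6-trifluorophenyl)propan-1-one (mixture of racemic diastereomers) | COC(C(O)c1c(F)cc(F)cc1F)C(=O)c1ccc(OCC=C(C)C)cc1
F6 | step 5 | 3-methoxy-2-[4-(3-methylbut-2-enyloxy)phenyl]-5,7-bis(prop-2-enyloxy)-4H-chromen-4-one | COc1c(-c2ccc(OCC=C(C)C)cc2)oc2cc(OCC=C)cc(OCC=C)c2c1=O
A1 | direct plan | kojic acid (5-hydroxy-2-(hydroxymethyl)-4H-pyran-4-one) | O=c1cc(CO)occ1O
A2 | direct plan | 2-(hydroxymethyl)-5-methoxy-6-[4-(3-methylbut-2-enyloxy)phenyl]-4H-pyran-4-one | COc1c(-c2ccc(OCC=C(C)C)cc2)oc(CO)cc1=O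
A3 | direct plan | 2-(diazoacetyl)-5-methoxy-6-[4-(3-methylbut-2-enyloxy)phenyl]-4H-pyran-4-one | COc1c(-c2ccc(OCC=C(C)C)cc2)oc(C(=O)C=[N+]=[N-])cc1=O
A4 | direct plan | (ethynyloxy)triisopropylsilane | C#CO[Si](C(C)C)(C(C)C)C(C)C
A5 | direct plan | 5-hydroxy-3-methoxy-2-[4-(3-methylbut-2-enyloxy)phenyl]-7-(triisopropylsilyloxy)-4H-chromen-4-one | COc1c(-c2ccc(OCC=C(C)C)cc2)oc2cc(O[Si](C(C)C)(C(C)C)C(C)C)cc(O)c2c1=O
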